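**Plan**

1. Numbering (eudesmane, used in the text; names use naphthalene locants): ring A = C10–C1–C2–C3–C4–C5 (C10 quaternary methyl carbon, C5 ring-fusion CH, C3 secondary carbinol, C4 methyl carbinol); ring B = C5–C6–C7–C8–C9–C10 (C6 benzoyloxy carbon, C7 isopropyl carbon); β is the face of the C10 methyl.
2. Retrosynthetic cuts, in order: the benzoate C–O bond; C3–OH back to a ketone; the C3 ketone back to a C1-carbonyl/C3-methoxy vinylogous ester (the C1 oxygen is a helper); the C6 oxygen back to an allylic CH2 beside a C7=C8 bond; the C4–CH3 bond back to a C4 ketone; last, ring B at C9–C10 and C5–C6 (retro-Diels–Alder).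
3. Enabling feature: the adjacent ring-fusion carbons C5 and C10 are flanked by C4 and C1, which can both be carbonyls, and C3 carries oxygen. Ring A is therefore a masked 2-methoxy-5-methyl-1,4-benzoquinone whose C5=C10 bond is a dienophile, and C6–C7(iPr)=C8–C9 is 2-isopropylbutadiene.
4. Forward: ring A is bought as the quinone; ring B arises in one cycloaddition (step 2); then C4 methyl, C6 oxygen, ring B saturation, ring A unmasking, benzoate, C3 carbinol.
5. Stereochemistry: C10 (absolute) from the catalyst-controlled cycloaddition; C5 by equilibration to the trans-fused dione; C4 by attack anti to the angular methyl; C7 by hydrogenation anti to it; C6 by hydride attack anti to the two syn-axial β groups; C3 by hydroxyl-directed hydride delivery.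

Key step: step 2

Assumption: the (S)-configured catalyst is taken to expose the quinone face that leads to 5 as drawn; if the sense of induction is the opposite, the mirror-image catalyst from the (R)-amino alcohol is used.

**Route**

Step 1
Reactants: 1 3-methylbut-1-yne; 2 ethene
Product: 3 2-(propan-2-yl)buta-1,3-diene
Conditions: second-generation Grubbs catalyst RuCl2(=CHPh)(PCy3)(H2IMes) (2 mol%), ethene (4 atm), CH2Cl2, 25 °C
Reagents that add atoms: none
Why: Ene–yne cross-metathesis of a terminal alkyne with ethene should give the 2-substituted butadiene directly, with no stereocenter formed.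

Step 2
Reactants: 3 2-(propan-2-yl)buta-1,3-diene; 4 2-methoxy-5-methylcyclohexa-2,5-diene-1,4-dione
Product: 5 (4aR,8aS)-2-methoxy-4a-methyl-7-(propan-2-yl)-4a,5,8,8a-tetrahydronaphthalene-1,4-dione
Conditions: 3 (3 equiv), salt of (S)-3,3-bis(3,5-dimethylphenyl)-1-(2-methylphenyl)tetrahydro-1H,3H-pyrrolo[1,2-c][1,3,2]oxazaborole with Tf2NH (20 mol%), CH2Cl2, −78 to −40 °C
Reagents that add atoms: none
Why: The protonated oxazaborolidine is a chiral cationic boron Lewis acid that should bind the more basic, vinylogous-ester carbonyl of 4 (the one conjugated with the methoxy group, future C1), after which the methyl-substituted quinone double bond undergoes a concerted, asynchronous Diels–Alder reaction with 3; the closest known reaction types are the oxazaborolidinium-catalysed Diels–Alder reaction of 1,4-benzoquinones and, for the orientation, the BF3-promoted addition of 2-substituted dienes to this same quinone. Ring B is closed in one [4+2] cycloaddition, suprafacial on both partners, in which the diene CH2 next to the isopropyl-bearing carbon bonds to the unsubstituted quinone carbon (C5–C6) and the other diene terminus forms the C9–C10 bond at the methyl-bearing carbon. Suprafacial addition makes the C5 hydrogen and the C10 methyl cis, and because both diene termini are CH2 the endo and exo modes give the same product, so the only stereochemical variable is the enantiotopic face, which the aryl groups of the catalyst should fix by covering one face of the bound quinone. The step needs site selectivity, which the methoxy group secures by deactivating its own double bond, and regioselectivity, which the same group secures by making the remote carbonyl the Lewis-basic site, so that the isopropyl group ends para to that carbonyl, at C7 and not at C8.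

Step 3
Reactants: 5 (4aR,8aS)-2-methoxy-4a-methyl-7-(propan-2-yl)-4a,5,8,8a-tetrahydronaphthalene-1,4-dione
Product: 6 (4aR,8aR)-2-methoxy-4a-methyl-7-(propan-2-yl)-4a,5,8,8a-tetrahydronaphthalene-1,4-dione
Conditions: DBU (0.1 equiv), toluene, 0 to 25 °C
Reagents that add atoms: none
Why: Base-mediated epimerization through the C4 enolate (thermodynamic control) should convert the cis-fused into the more stable trans-fused enedione, inverting C5 so that its hydrogen is anti to the angular methyl.

Step 4
Reactants: 6 (4aR,8aR)-2-methoxy-4a-methyl-7-(propan-2-yl)-4a,5,8,8a-tetrahydronaphthalene-1,4-dione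
Product: 7 (4R,4aR,8aR)-4-hydroxy-3-methoxy-4,8a-dimethyl-6-(propan-2-yl)-4a,5,8,8a-tetrahydronaphthalen-1(4H)-one
Conditions: MeMgBr (1.2 equiv), CeCl3 (1.5 equiv), THF, −78 °C; aq. NH4Cl
Reagents that add atoms: methylmagnesium bromide, C[Mg]Br
Why: 1,2-Addition of the organocerium reagent made from the Grignard reagent should occur at the ketone-like C4 carbonyl and not at the vinylogous-ester carbonyl, and from the α face because the β face is blocked by the syn-axial angular methyl, which sets C4 with its hydroxyl cis to that methyl.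

Step 5
Reactants: 7 (4R,4aR,8aR)-4-hydroxy-3-methoxy-4,8a-dimethyl-6-(propan-2-yl)-4a,5,8,8a-tetrahydronaphthalen-1(4H)-one
Product: 9 (4R,4aR,8aR)-4-hydroxy-3-methoxy-4,8a-dimethyl-6-(propan-2-yl)-4a,8-dihydronaphthalene-1,5(4H,8aH)-dione, via allylic alcohol 8 (not isolated)
Conditions: SeO2 (cat.), t-BuOOH (3 equiv), CH2Cl2, 0 to 25 °C; aqueous work-up, then Dess–Martin periodinane (1.5 equiv), NaHCO3, CH2Cl2, 25 °C
Reagents that add atoms: tert-butyl hydroperoxide, CC(C)(C)OO
Why: Selenium dioxide allylic oxidation (ene reaction, then [2,3]-sigmatropic shift) should attack the ring CH2 on the more substituted end of the trisubstituted C7=C8 bond, that is C6, and Dess–Martin oxidation of the epimeric allylic alcohols removes the new stereocenter and gives the enone.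

Step 6
Reactants: 9 (4R,4aR,8aR)-4-hydroxy-3-methoxy-4,8a-dimethyl-6-(propan-2-yl)-4a,8-dihydronaphthalene-1,5(4H,8aH)-dione
Product: 10 (4R,4aR,6S,8aR)-4-hydroxy-3-methoxy-4,8a-dimethyl-6-(propan-2-yl)-4a,6,7,8-tetrahydronaphthalene-1,5(4H,8aH)-dione
Conditions: H2 (1 atm), Pd/C (10%), EtOAc, 25 °C
Reagents that add atoms: none
Why: Heterogeneous hydrogenation of the enone C7=C8 bond should deliver hydrogen from the α face, opposite the angular methyl, which places the isopropyl group β and equatorial (also the thermodynamic configuration of this epimerizable centre), while the electron-rich, hindered enol-ether double bond is expected to survive.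

Step 7
Reactants: 10 (4R,4aR,6S,8aR)-4-hydroxy-3-methoxy-4,8a-dimethyl-6-(propan-2-yl)-4a,6,7,8-tetrahydronaphthalene-1,5(4H,8aH)-dione
Product: 11 (4R,4aS,5R,6S,8aR)-4,5-dihydroxy-3-methoxy-4,8a-dimethyl-6-(propan-2-yl)-4a,5,6,7,8,8a-hexahydronaphthalen-1(4H)-one
Conditions: NaBH4, MeOH, −20 to 0 °C
Reagents that add atoms: none
Why: Borohydride reduction of the C6 ketone from the α face (equatorial attack), the β face being shielded by the syn-axial C10 methyl and C4 hydroxyl, should give the axial 6β-alcohol, while the vinylogous-ester carbonyl is too electron-rich to be reduced.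

Step 8
Reactants: 11 (4R,4aS,5R,6S,8aR)-4,5-dihydroxy-3-methoxy-4,8a-dimethyl-6-(propan-2-yl)-4a,5,6,7,8,8a-hexahydronaphthalen-1(4H)-one
Product: 13 (1R,4aS,7S,8R,8aS)-1,8-dihydroxy-1,4a-dimethyl-7-(propan-2-yl)-4a,5,6,7,8,8a-hexahydronaphthalen-2(1H)-one, via hydroxy enol ether 12 (not isolated)
Conditions: i-Bu2AlH (4 equiv), CH2Cl2, −78 to 0 °C; then 1 M HCl, THF, 0 to 25 °C
Reagents that add atoms: water, O
Why: Stork–Danheiser 1,3-carbonyl transposition, in which 1,2-reduction of the vinylogous ester and acid hydrolysis of the resulting γ-hydroxy enol ether expel the helper oxygen at C1 and methanol and unveil the C3 ketone as the C1=C2 enone, with no stereocenter created or touched.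

Step 9
Reactants: 13 (1R,4aS,7S,8R,8aS)-1,8-dihydroxy-1,4a-dimethyl-7-(propan-2-yl)-4a,5,6,7,8,8a-hexahydronaphthalen-2(1H)-one
Product: 14 (1R,2S,4aS,8R,8aS)-8-hydroxy-4a,8-dimethyl-7-oxo-2-(propan-2-yl)-1,2,3,4,4a,7,8,8a-octahydronaphthalen-1-yl benzoate
Conditions: BzCl (2 equiv), DMAP (0.3 equiv), pyridine, CH2Cl2, 0 to 40 °C
Reagents that add atoms: benzoyl chloride, O=C(Cl)c1ccccc1
Why: DMAP-catalysed acylation should esterify the only secondary hydroxyl (axial, at C6) with retention, the tertiary hydroxyl at C4 being too hindered to react.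

Step 10
Reactants: 14 (1R,2S,4aS,8R,8aS)-8-hydroxy-4a,8-dimethyl-7-oxo-2-(propan-2-yl)-1,2,3,4,4a,7,8,8a-octahydronaphthalen-1-yl benzoate
Product: 15 (1R,2S,4aS,8R,8aS)-8-hydroxy-4a,8-dimethyl-7-oxo-2-(propan-2-yl)decahydronaphthalen-1-yl benzoate
Conditions: H2 (1 atm), Pd/C (10%), EtOAc, 25 °C
Reagents that add atoms: none
Why: Catalytic hydrogenation of the disubstituted enone double bond should leave ketone and benzoate untouched and creates no stereocenter.

Step 11
Reactants: 15 (1R,2S,4aS,8R,8aS)-8-hydroxy-4a,8-dimethyl-7-oxo-2-(propan-2-yl)decahydronaphthalen-1-yl benzoate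
Product: 16 (1R,2S,4aS,7R,8R,8aS)-7,8-dihydroxy-4a,8-dimethyl-2-(propan-2-yl)decahydronaphthalen-1-yl benzoate
Conditions: Me4NBH(OAc)3 (5 equiv), AcOH/MeCN 1:1, −20 °C
Reagents that add atoms: none
Why: Evans–Saksena hydroxyl-directed reduction, in which the tertiary 4β-hydroxyl exchanges onto boron and delivers hydride to the adjacent C3 carbonyl from its own β face, should give the 3α-alcohol trans to it (the trans-diaxial diol) without touching the benzoate.

**Compound list**

1 | 3-methylbut-1-yne | C#CC(C)C | starting material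
2 | ethene | C=C | starting material
3 | 2-(propan-2-yl)buta-1,3-diene | C=CC(=C)C(C)C | intermediate
4 | 2-methoxy-5-methylcyclohexa-2,5-diene-1,4-dione | COC1=CC(=O)C(C)=CC1=O | starting material
5 | (4aR,8aS)-2-methoxy-4a-methyl-7-(propan-2-yl)-4a,5,8,8a-tetrahydronaphthalene-1,4-dione (cis-fused) | CC(C)C1=CC[C@@]2(C)C(=O)C=C(OC)C(=O)[C@H]2C1 | intermediate
6 | (4aR,8aR)-2-methoxy-4a-methyl-7-(propan-2-yl)-4a,5,8,8a-tetrahydronaphthalene-1,4-dione (trans-fused) | CC(C)C1=CC[C@@]2(C)C(=O)C=C(OC)C(=O)[C@@H]2C1 | intermediate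
7 | (4R,4aR,8aR)-4-hydroxy-3-methoxy-4,8a-dimethyl-6-(propan-2-yl)-4a,5,8,8a-tetrahydronaphthalen-1(4H)-one | CC(C)C1=CC[C@@]2(C)C(=O)C=C(OC)[C@](C)(O)[C@@H]2C1 | intermediate
8 | (4R,4aS,8aR)-4,5-dihydroxy-3-methoxy-4,8a-dimethyl-6-(propan-2-yl)-4a,5,8,8a-tetrahydronaphthalen-1(4H)-one, mixture of C5 epimers | CC(C)C1=CC[C@@]2(C)C(=O)C=C(OC)[C@](C)(O)[C@@H]2C1O | intermediate (not isolated)
9 | (4R,4aR,8aR)-4-hydroxy-3-methoxy-4,8a-dimethyl-6-(propan-2-yl)-4a,8-dihydronaphthalene-1,5(4H,8aH)-dione | CC(C)C1=CC[C@@]2(C)C(=O)C=C(OC)[C@](C)(O)[C@@H]2C1=O | intermediate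
10 | (4R,4aR,6S,8aR)-4-hydroxy-3-methoxy-4,8a-dimethyl-6-(propan-2-yl)-4a,6,7,8-tetrahydronaphthalene-1,5(4H,8aH)-dione | CC(C)[C@@H]1CC[C@@]2(C)C(=O)C=C(OC)[C@](C)(O)[C@@H]2C1=O | intermediate
11 | (4R,4aS,5R,6S,8aR)-4,5-dihydroxy-3-methoxy-4,8a-dimethyl-6-(propan-2-yl)-4a,5,6,7,8,8a-hexahydronaphthalen-1(4H)-one | CC(C)[C@@H]1CC[C@@]2(C)C(=O)C=C(OC)[C@](C)(O)[C@@H]2[C@@H]1O | intermediate
12 | (4R,4aS,5R,6S,8aR)-3-methoxy-4,8a-dimethyl-6-(propan-2-yl)-1,4,4a,5,6,7,8,8a-octahydronaphthalene-1,4,5-triol, mixture of C1 epimers | CC(C)[C@@H]1CC[C@@]2(C)C(O)C=C(OC)[C@](C)(O)[C@@H]2[C@@H]1O | intermediate (not isolated)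
13 | (1R,4aS,7S,8R,8aS)-1,8-dihydroxy-1,4a-dimethyl-7-(propan-2-yl)-4a,5,6,7,8,8a-hexahydronaphthalen-2(1H)-one | CC(C)[C@@H]1CC[C@@]2(C)C=CC(=O)[C@](C)(O)[C@@H]2[C@@H]1O | intermediate
14 | (1R,2S,4aS,8R,8aS)-8-hydroxy-4a,8-dimethyl-7-oxo-2-(propan-2-yl)-1,2,3,4,4a,7,8,8a-octahydronaphthalen-1-yl benzoate | CC(C)[C@@H]1CC[C@@]2(C)C=CC(=O)[C@](C)(O)[C@@H]2[C@@H]1OC(=O)c1ccccc1 | intermediate
15 | (1R,2S,4aS,8R,8aS)-8-hydroxy-4a,8-dimethyl-7-oxo-2-(propan-2-yl)decahydronaphthalen-1-yl benzoate | CC(C)[C@@H]1CC[C@@]2(C)CCC(=O)[C@](C)(O)[C@@H]2[C@@H]1OC(=O)c1ccccc1 | intermediate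
16 | (1R,2S,4aS,7R,8R,8aS)-7,8-dihydroxy-4a,8-dimethyl-2-(propan-2-yl)decahydronaphthalen-1-yl benzoate | CC(C)[C@@H]1CC[C@@]2(C)CC[C@@H](O)[C@](C)(O)[C@@H]2[C@@H]1OC(=O)c1ccccc1 | target

**Count and risks**

Total step count: 11. Longest linear sequence: 11 steps (1 to 16; the quinone 4 enters at step 2).

Step 2 is the riskiest. The chiral boron cation may bind the other quinone carbonyl, or discriminate the two faces of the methyl-substituted double bond poorly, which would erode the orientation or the enantiomeric purity. The fallback sets out from 3 and 4 and returns at 7, using known chemistry. BF3·OEt2 (1 equiv) in CH2Cl2 at −78 to −20 °C, the achiral Lewis acid that gives this orientation on this quinone, should give the racemic cis adduct F1. DBU equilibrates it to the racemic trans-fused dione F2. The lithium salt of (S)-N,S-dimethyl-S-phenylsulfoximine (n-BuLi, THF, −78 °C) should add to the ketone-like carbonyl anti to the angular methyl and give the β-hydroxysulfoximine F3 together with its diastereomer F4, which arises from the mirror-image ketone. The two are separated by chromatography, and Raney nickel (W-2, wet THF, 25 °C) cleaves the C–S bond of F3 to the methyl group of 7. The resolving agent thus doubles as the methyl source.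

Step 3 is the second risk. The equilibration may stop at a mixture of ring-fusion epimers or be accompanied by base-induced decomposition of the enedione. The fallback sets out from 5 and returns at 6, replacing thermodynamic by kinetic control. TBSOTf and Et3N in CH2Cl2 at −78 °C should give the silyl dienol ether F5, in which the ring-fusion carbon is sp2. HF·pyridine in THF at −78 °C then protonates that carbon from the face opposite the angular methyl and frees the ketone, which should give 6.

Step 11 is the third risk. Slow exchange at the hindered tertiary hydroxyl may let undirected reduction compete and produce the equatorial 3β-alcohol. The fallback goes from 15 directly to 16 and replaces substrate direction by reagent control. K[(s-Bu)3BH] in THF at −78 °C is a bulky hydride that attacks cyclohexanones along the equatorial direction and is known to give axial alcohols from 3-ketones flanked by a fully substituted C4. No new compound is formed.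

**Further compounds**

F1 | step 2 | racemic (4aR,8aS)-2-methoxy-4a-methyl-7-(propan-2-yl)-4a,5,8,8a-tetrahydronaphthalene-1,4-dione (one enantiomer drawn) | CC(C)C1=CC[C@@]2(C)C(=O)C=C(OC)C(=O)[C@H]2C1
F2 | step 2 | racemic (4aR,8aR)-2-methoxy-4a-methyl-7-(propan-2-yl)-4a,5,8,8a-tetrahydronaphthalene-1,4-dione (one enantiomer drawn) | CC(C)C1=CC[C@@]2(C)C(=O)C=C(OC)C(=O)[C@@H]2C1
F3 | step 2 | (4R,4aR,8aR)-4-hydroxy-3-methoxy-8a-methyl-4-{[(S)-N-methyl-S-phenylsulfonimidoyl]methyl}-6-(propan-2-yl)-4a,5,8,8a-tetrahydronaphthalen-1(4H)-one | CC(C)C1=CC[C@@]2(C)C(=O)C=C(OC)[C@](C[S@@](=O)(=NC)c3ccccc3)(O)[C@@H]2C1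
F4 | step 2 | (4S,4aS,8aS)-4-hydroxy-3-methoxy-8a-methyl-4-{[(S)-N-methyl-S-phenylsulfonimidoyl]methyl}-6-(propan-2-yl)-4a,5,8,8a-tetrahydronaphthalen-1(4H)-one | CC(C)C1=CC[C@]2(C)C(=O)C=C(OC)[C@@](C[S@@](=O)(=NC)c3ccccc3)(O)[C@H]2C1
F5 | step 3 | (8aR)-4-[(tert-butyldimethylsilyl)oxy]-3-methoxy-8a-methyl-6-(propan-2-yl)-8,8a-dihydronaphthalen-1(5H)-one | CC(C)C1=CC[C@@]2(C)C(=O)C=C(OC)C(O[Si](C)(C)C(C)(C)C)=C2C1
F0 | step 11 | none | none
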